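The route cuts the seven-membered carbocycle C3–C4–C5–C6–C7–C10–C11 of the homoadamantane cage at C5–C6 and C3–C11. The key step exploits that this ring joins the two quaternary, prenyl-bearing carbons C3 and C5 of ring A through a four-carbon chain with allylic ends. One palladium-catalysed double allylic alkylation forms both bonds, dearomatizes ring A, closes a bicyclo[4.3.1]decane and sets C3, C5 and C11. Its precursors are symmetric 3,5-diprenyl-2,4,6-trihydroxybenzophenone and an (R)-configured ten-carbon unit bearing a primary allylic chloride and a secondary allylic methyl carbonate. Cationic C1–C8 closure and a peroxyl radical cascade finish the target.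

Key step: step 10

Atom labels: ring A = C1 (benzoyl-bearing), C2, C3, C4, C5, C9. C6H2 sits on C5, followed by C7. C8Me2 lies between C7 and C1. C10H2 and C11 link C7 to C3, and C12 is the carbon on C11. C17H2–C18H=C19Me2 is the prenyl group on C3. Seen from the C7 side of ring A, C1→C2→C3→C4→C5→C9 runs counterclockwise in the series made here.

Assumption: the (R,R)-ligand is taken to give the C5 configuration drawn; no reliable model predicts the sense of induction for this nucleophile, so the (S,S)-ligand would be used if a trial shows the opposite sense.

Step 1
Reactants: 1 phloroglucinol; 2 benzoyl chloride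
Product: 3 2,4,6-trihydroxybenzophenone
Conditions: AlCl3 (4 equiv), PhNO2, 65 °C; then aq. HCl
Reagents that add atoms: none
Why: Friedel–Crafts acylation of the symmetric, very electron-rich ring stops after one acylation because the aryl ketone formed is deactivated and held as its aluminium chelate.

Step 2
Reactants: 3 2,4,6-trihydroxybenzophenone; 4 prenyl bromide (2 equiv)
Product: 5 3,5-diprenyl-2,4,6-trihydroxybenzophenone
Conditions: KOH (2.1 equiv), H2O, 0 °C → rt
Reagents that add atoms: none
Why: C-alkylation of an ambident phenolate, in which water hydrogen-bonds the oxygens of the acylphloroglucinolate so that the soft allylic bromide is taken up by the two free ring carbons, while two equivalents at 0 °C limit dearomatizing over-alkylation.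

Step 3
Reactants: 6 diethyl succinate; 7 acetone
Product: 8 3-(ethoxycarbonyl)-4-methylpent-3-enoic acid
Conditions: KOt-Bu, t-BuOH, reflux; then aq. HCl
Reagents that add atoms: none
Why: Stobbe condensation (aldol addition, lactonization, E1cB ring opening) gives the isopropylidene half-ester, so the two carboxyl carbons, later C6 and C11, leave the step already differentiated.

Step 4
Reactants: 8 3-(ethoxycarbonyl)-4-methylpent-3-enoic acid
Product: 10 ethyl 2-{2-[methoxy(methyl)amino]-2-oxoethyl}-3-methylbut-2-enoate, via acyl imidazolide 9 (not isolated)
Conditions: 1,1'-carbonyldiimidazole, CH2Cl2, rt; then MeNH(OMe)·HCl, rt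
Reagents that add atoms: N,O-dimethylhydroxylamine hydrochloride, CNOC.Cl; 1,1'-carbonyldiimidazole, O=C(n1ccnc1)n1ccnc1 (its imidazolyl group stays only in 9)
Why: Weinreb amide formation through the acyl imidazolide activates only the free acid and leaves the hindered conjugated ester alone.

Step 5
Reactants: 10 Weinreb amide; 11 isopropenylmagnesium bromide (1.5 equiv)
Product: 12 ethyl 5-methyl-4-oxo-2-(propan-2-ylidene)hex-5-enoate
Conditions: THF, −20 → 0 °C; cold aq. NH4Cl
Reagents that add atoms: none
Why: Weinreb ketone synthesis, in which the chelated tetrahedral adduct stops after one addition, the tetrasubstituted acrylate ester is too hindered to compete, and a cold, weakly acidic quench avoids migration of the C7=C8 double bond.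

Step 6
Reactants: 12 ethyl 5-methyl-4-oxo-2-(propan-2-ylidene)hex-5-enoate
Product: 14 (5R)-5-(prop-1-en-2-yl)-3-(propan-2-ylidene)oxolan-2-one, via (R)-hydroxy ester 13 (not isolated)
Conditions: (S)-Me-CBS oxazaborolidine (0.2 equiv), catecholborane (1.5 equiv), toluene, −78 °C; MeOH, then H2O; then pyridinium p-toluenesulfonate (0.1 equiv), toluene, 40 °C
Reagents that add atoms: none
Why: Corey–Bakshi–Shibata reduction in which the isopropenyl group acts as the large substituent, so the (S)-oxazaborolidine should give the (R)-carbinol at C11, catecholborane at −78 °C sparing alkenes and ester, and mild acid then closes the five-membered lactone.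

Step 7
Reactants: 14 (5R)-lactone
Product: 15 (3R)-5-(hydroxymethyl)-2,6-dimethylhepta-1,5-dien-3-ol
Conditions: i-Bu2AlH (3.5 equiv), CH2Cl2, −78 → 0 °C; aq. potassium sodium tartrate
Reagents that add atoms: none
Why: Hydride reduction of the α-alkylidene lactone by 1,2-delivery gives the primary allylic alcohol at C6 and frees the C11 hydroxyl without touching the alkenes or the stereocentre.

Step 8
Reactants: 15 (3R)-diol
Product: 17 (3R)-5-(chloromethyl)-2,6-dimethylhepta-1,5-dien-3-ol, via primary allylic mesylate 16 (not isolated)
Conditions: MsCl (1.05 equiv), LiCl (3 equiv), 2,4,6-collidine, DMF, 0 °C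
Reagents that add atoms: lithium chloride, [Li+].[Cl-]; methanesulfonyl chloride, CS(=O)(=O)Cl (its mesyl group stays only in 16)
Why: Collington–Meyers chlorination mesylates only the unhindered primary allylic hydroxyl and chloride displaces it in situ without allylic shift; a chloride is chosen over a bromide because it resists ring closure by the free C11 hydroxyl here and uncatalysed attack by the phenolate in step 10.

Step 9
Reactants: 17 (3R)-chloro alcohol
Product: 18 (3R)-5-(chloromethyl)-2,6-dimethylhepta-1,5-dien-3-yl methyl carbonate
Conditions: ClCO2Me (1.5 equiv), pyridine, CH2Cl2, 0 °C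
Reagents that add atoms: methyl chloroformate, COC(=O)Cl
Why: O-acylation of the secondary allylic alcohol proceeds with retention at C11, is run cold and briefly so that pyridine does not quaternize the allylic chloride, and installs a leaving group that later releases its own base (methoxide) on ionization.

Step 10
Reactants: 5 3,5-diprenyl-2,4,6-trihydroxybenzophenone; 18 (3R)-chloride carbonate
Product: 20 C7-isopropylidene C11-exo-isopropenyl bicyclo[4.3.1]decane benzoyl enol, via C5-monoalkylated cyclohexadienone 19 (not isolated)
Conditions: Pd2(dba)3·CHCl3 (5 mol %), (R,R)-DACH-phenyl bisphosphine [(1R,2R)-N,N'-bis(2-diphenylphosphinobenzoyl)cyclohexane-1,2-diamine, 12 mol %], Cs2CO3 (1.1 equiv), degassed toluene, 0 °C, slow addition of 18; then dilution to 0.01 M, 60 °C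
Reagents that add atoms: none
Why: Proposed new method: zerovalent palladium ionises the primary allylic chloride of 18 first, the caesium phenolate of 5 attacks the unsubstituted terminus C6 of that π-allyl through one prenyl-bearing ring carbon (C5–C6, ring A dearomatized, 19), and on warming the secondary carbonate ionises with loss of CO2, the released methoxide deprotonates 19, and C3 attacks C11. The closest known reaction type is the palladium-catalysed dearomative conjunctive allylic annulation of acylphloroglucinols, a double Tsuji–Trost alkylation in which a single 2-methylenepropane-1,3-diyl unit gives bicyclo[3.3.1]nonanes; new here are two separate allyl termini joined through C7 and C10 and the larger ring. The carbocycle C3–C4–C5–C6–C7–C10–C11 closes 7-exo at the internal allyl terminus, helped by the bulky C7 isopropylidene group that folds the axial tether back over ring A, whereas attack at the CH2 terminus would be a 9-endo closure to a bridged ring holding a trisubstituted alkene. C5 is set by the chiral ligand, which must tell apart the two enantiotopic faces of each prenylated carbon of 5; C3 follows from C5 because the tether can only span the ring on the face it occupies; C11 is set by double inversion (net retention) at the (R)-carbonate carbon and, if the π-allyl faces exchange through the CH2 terminus, by the same preference for the isopropenyl–palladium unit to sit exo, on the side of the one-carbon C4 bridge. The step needs chloride-before-carbonate order, carbon over oxygen attack and C3 over C1: the halide reacts with zerovalent palladium at 0 °C where the hindered carbonate is inert, allyl enol ethers re-ionise so that O-allylation is reversible, and the benzoyl-bearing C1 is the most delocalised, least nucleophilic carbon of the trione anion. The chloride in place of a bromide keeps uncatalysed, racemic SN2 alkylation of the phenolate slow against the ligand-controlled path.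

Step 11
Reactants: 20 bicyclo[4.3.1]decane benzoyl enol
Product: 21 homoadamantane tetraketone with C11 isopropenyl group
Conditions: Tf2NH (10 mol %), CH2Cl2, −40 → 0 °C
Reagents that add atoms: none
Why: Biomimetic cationic cyclization (intramolecular Markovnikov hydroalkylation) in which protonation of the tetrasubstituted C7=C8 alkene on its outer face is assisted by the enol π-system lying across the ring, C1 as the only nucleophilic carbon left captures the C8 cation in a six-membered closure, C1 and C7 are fixed by the cage geometry, and a catalytic strong acid at low temperature is meant to leave the unassisted prenyl and isopropenyl groups untouched.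

Step 12
Reactants: 21 homoadamantane tetraketone
Product: 22 C12 triethylsilyl peroxide
Conditions: Co(thd)2 (10 mol %), Et3SiH (1.5 equiv), O2 (1 atm, saturated solution), ClCH2CH2Cl, rt
Reagents that add atoms: dioxygen, O=O; triethylsilane, CC[SiH](CC)CC
Why: Mukaiyama–Isayama hydroperoxysilylation, in which cobalt-hydride hydrogen-atom transfer goes fastest to the terminal CH2 of the 1,1-disubstituted alkene, the tertiary C12 radical is trapped by O2 in saturated solution before it can add to the neighbouring prenyl group, and limiting the silane should spare the two trisubstituted alkenes.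

Step 13
Reactants: 22 C12 triethylsilyl peroxide
Product: 23 C12 hydroperoxide
Conditions: aq. HF (48 %), MeCN, 0 °C
Reagents that add atoms: none
Why: Fluoride-driven Si–O cleavage under acidic conditions frees the tertiary hydroperoxide without exposing the non-enolizable β-tricarbonyl array, which is prone to retro-Claisen cleavage, to a basic nucleophile.

Step 14
Reactants: 23 C12 hydroperoxide
Product: 24 target CNP0215795.1
Conditions: t-BuON=NOt-Bu (0.2 equiv), t-BuOOH (2 equiv), O2 (1 atm), benzene, 40 °C
Reagents that add atoms: dioxygen, O=O
Why: Peroxyl radical cyclization–oxygenation chain in which tert-butoxyl radicals abstract the OO–H hydrogen, the C12 peroxyl radical adds 7-exo to C18 of the adjacent C3 prenyl group, the tertiary C19 radical takes up O2 and the new peroxyl radical propagates by abstracting hydrogen from a hydroperoxide, C18 being expected as (S) because the twist-chair transition state that keeps the O–O unit away from the C4 carbonyl oxygen turns the C19 terminus outward from the cage.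

Compound list
1 | phloroglucinol | Oc1cc(O)cc(O)c1 | starting material
2 | benzoyl chloride | O=C(Cl)c1ccccc1 | starting material
3 | 2,4,6-trihydroxybenzophenone | O=C(c1ccccc1)c1c(O)cc(O)cc1O | intermediate
4 | prenyl bromide (1-bromo-3-methylbut-2-ene) | CC(C)=CCBr | starting material
5 | 3,5-diprenyl-2,4,6-trihydroxybenzophenone | CC(C)=CCc1c(O)c(CC=C(C)C)c(O)c(C(=O)c2ccccc2)c1O | intermediate
6 | diethyl succinate | CCOC(=O)CCC(=O)OCC | starting material
7 | acetone | CC(C)=O | starting material
8 | 3-(ethoxycarbonyl)-4-methylpent-3-enoic acid | CCOC(=O)C(CC(=O)O)=C(C)C | intermediate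
9 | ethyl 2-[2-(imidazol-1-yl)-2-oxoethyl]-3-methylbut-2-enoate (acyl imidazolide, not isolated) | CCOC(=O)C(CC(=O)n1ccnc1)=C(C)C | intermediate
10 | ethyl 2-{2-[methoxy(methyl)amino]-2-oxoethyl}-3-methylbut-2-enoate | CCOC(=O)C(CC(=O)N(C)OC)=C(C)C | intermediate
11 | isopropenylmagnesium bromide (commercial THF solution) | CC(=C)[Mg]Br | starting material
12 | ethyl 5-methyl-4-oxo-2-(propan-2-ylidene)hex-5-enoate | CCOC(=O)C(CC(=O)C(C)=C)=C(C)C | intermediate
13 | ethyl (4R)-4-hydroxy-5-methyl-2-(propan-2-ylidene)hex-5-enoate (not isolated) | CCOC(=O)C(=C(C)C)C[C@@H](O)C(C)=C | intermediate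
14 | (5R)-5-(prop-1-en-2-yl)-3-(propan-2-ylidene)oxolan-2-one | CC(=C)[C@H]1CC(=C(C)C)C(=O)O1 | intermediate
15 | (3R)-5-(hydroxymethyl)-2,6-dimethylhepta-1,5-dien-3-ol | OCC(=C(C)C)C[C@@H](O)C(C)=C | intermediate
16 | (4R)-4-hydroxy-5-methyl-2-(propan-2-ylidene)hex-5-en-1-yl methanesulfonate (not isolated) | CS(=O)(=O)OCC(=C(C)C)C[C@@H](O)C(C)=C | intermediate
17 | (3R)-5-(chloromethyl)-2,6-dimethylhepta-1,5-dien-3-ol | ClCC(=C(C)C)C[C@@H](O)C(C)=C | intermediate
18 | (3R)-5-(chloromethyl)-2,6-dimethylhepta-1,5-dien-3-yl methyl carbonate | ClCC(=C(C)C)C[C@@H](OC(=O)OC)C(C)=C | intermediate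
19 | (6S)-2-benzoyl-3,5-dihydroxy-6-[(4R)-4-(methoxycarbonyloxy)-5-methyl-2-(propan-2-ylidene)hex-5-en-1-yl]-4,6-diprenylcyclohexa-2,4-dien-1-one (ring position 6 = C5; not isolated) | O=C1C(C(=O)c2ccccc2)=C(O)C(CC=C(C)C)=C(O)[C@]1(CC=C(C)C)CC(=C(C)C)C[C@@H](OC(=O)OC)C(C)=C | intermediate
20 | bicyclo[4.3.1]decane with bridgeheads C3 and C5 (each prenylated), one-carbon bridge C4=O, bridge C2(=O)–C1(benzoyl)=C9(OH), bridge C6H2–C7(=C8Me2)–C10H2–C11H; isopropenyl on C11 exo, on the C4 side | CC(C)=CC[C@]12CC(=C(C)C)C[C@H](C(C)=C)[C@](CC=C(C)C)(C1=O)C(=O)C(C(=O)c1ccccc1)=C2O | intermediate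
21 | homoadamantane 2,4,9-trione with C1 benzoyl, C3 and C5 prenyl, C8 gem-dimethyl, C7–H outward, C11 isopropenyl on the C4 side | CC(C)=CC[C@]12C[C@@H]3C[C@H](C(C)=C)[C@](CC=C(C)C)(C1=O)C(=O)[C@](C(=O)c1ccccc1)(C2=O)C3(C)C | intermediate
22 | as 21, with C11 bearing C12Me2–OOSiEt3 | CC(C)=CC[C@]12C[C@@H]3C[C@H](C(C)(C)OO[Si](CC)(CC)CC)[C@](CC=C(C)C)(C1=O)C(=O)[C@](C(=O)c1ccccc1)(C2=O)C3(C)C | intermediate
23 | as 21, with C11 bearing C12Me2–OOH | CC(C)=CC[C@]12C[C@@H]3C[C@H](C(C)(C)OO)[C@](CC=C(C)C)(C1=O)C(=O)[C@](C(=O)c1ccccc1)(C2=O)C3(C)C | intermediate
24 | CNP0215795.1: cage of 21 fused at C3–C11 to the 1,2-dioxepane C11–C12Me2–O–O–C18H–C17H2–C3, C18 bearing C19Me2–OOH; (1R,3R,5S,7S,11S,18S) in the labels used here | CC(C)=CC[C@]12C[C@@H]3C[C@@H]4C(C)(C)OO[C@H](C(C)(C)OO)C[C@@]4(C1=O)C(=O)[C@](C(=O)c1ccccc1)(C2=O)C3(C)C | target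

Total step count: 14. Longest linear sequence: 12 steps (steps 3–14, from diethyl succinate).

Steps most likely to fail

1. Step 10.
What may go wrong:
- ring closure through the terminal allyl carbon in place of C11;
- loss of a doubly allylic C10 proton from the second π-allyl before the slow ring closure;
- weak discrimination between the two enantiotopic faces of each prenylated ring carbon in the first alkylation.

Fallback (sets out from 5 and 18, comes back at 20): the two bond formations are separated and neither depends on a palladium π-allyl. The lithium phenolate of 5 (LiN(SiMe3)2, THF, 0 °C, catalytic NaI) is C-alkylated by the chloride of 18. This is a plain SN2 alkylative dearomatization, a known reaction of this arene class. Because C11 is already (R), the alkylation gives 19 together with the C5-epimeric dienone F1. These are diastereomers that can be separated on silica, so the absolute configuration no longer rests on a ligand. Isolated 19 is then closed to 20 with RhCl(PPh3)3 (10 mol %) and P(OMe)3 (40 mol %) in THF at 40 °C. In this rhodium-catalysed allylic alkylation the enyl intermediates are substituted at the carbon that carried the carbonate, with net retention.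

2. Step 11.
What may go wrong:
- competing protonation of the isopropenyl or prenyl groups followed by capture by an enol oxygen;
- migration of the isopropenyl double bond toward C11, with loss of that stereocentre;
- oxygen rather than carbon capture of the C8 cation.

Fallback (sets out from 20, comes back at 21): the proton is replaced by an iodonium ion, for which the tetrasubstituted alkene is the best donor in the molecule. Iodocarbocyclization (I2, KI, KHCO3, THF–H2O, rt) is a known way of closing such cores from enolized triones. It should add iodine to the outer face of C7 while C1 attacks C8, giving the C7-iodo cage F2. Radical deiodination ((Me3Si)3SiH, AIBN, toluene, 80 °C) then delivers hydrogen to the only open face of the bridgehead radical and gives 21.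

3. Step 14.
What may go wrong:
- the 7-exo addition being too slow against allylic hydrogen abstraction and radical termination;
- poor facial selectivity at C18;
- reversible addition of the hydroperoxide to the nearby C4 carbonyl, draining the chain carrier.

Fallback (sets out from 23, comes back at 24): a polar, metal-mediated closure replaces the radical one. Divalent palladium (Pd(OAc)2 10 mol %, pyridine, 1,4-benzoquinone, dioxane, 60 °C) activates the C18=C19 alkene for attack of the hydroperoxide oxygen at C18, a Wacker-type cyclization of an unsaturated hydroperoxide. β-Hydride elimination toward a methyl group then gives the C18-isopropenyl dioxepane F3. A second hydroperoxysilylation as in step 12 converts this new 1,1-disubstituted alkene into the C19 triethylsilyl peroxide F4. Aq. HF in MeCN as in step 13 gives 24.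

Further compounds
F1 | step 10 | C5-epimeric dienone, (6R)-epimer of 19 | O=C1C(C(=O)c2ccccc2)=C(O)C(CC=C(C)C)=C(O)[C@@]1(CC=C(C)C)CC(=C(C)C)C[C@@H](OC(=O)OC)C(C)=C
F2 | step 11 | C7-iodo cage (21 with iodine in place of the outward C7 hydrogen) | CC(C)=CC[C@]12C[C@]3(I)C[C@H](C(C)=C)[C@](CC=C(C)C)(C1=O)C(=O)[C@](C(=O)c1ccccc1)(C2=O)C3(C)C
F3 | step 14 | C18-isopropenyl dioxepane | CC(C)=CC[C@]12C[C@@H]3C[C@@H]4C(C)(C)OO[C@H](C(C)=C)C[C@@]4(C1=O)C(=O)[C@](C(=O)c1ccccc1)(C2=O)C3(C)C
F4 | step 14 | C19 triethylsilyl peroxide of the target | CC(C)=CC[C@]12C[C@@H]3C[C@@H]4C(C)(C)OO[C@H](C(C)(C)OO[Si](CC)(CC)CC)C[C@@]4(C1=O)C(=O)[C@](C(=O)c1ccccc1)(C2=O)C3(C)C
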